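**Retrosynthetic overview**
1. Target 11 ⇒ depside aldehyde 10: the B-ring CO2H is carried as CHO and oxidised last (Pinnick), so no carboxyl protecting group is needed.
2. 10 ⇒ depside ester C(=O)–O disconnection into A-ring acid 5 and B-ring phenol 8 (TFAA-mediated esterification).
3. 5 and 8 ⇒ both from 2,4-dihydroxy-6-pentylbenzaldehyde 3, using the chelated 2-OH / free 4-OH difference (A: 4-OMe, then CHO→CO2H; B: 4-OMOM, 2-OMe, MOM off).
4. 3 ⇒ olivetol 1 by Vilsmeier–Haack formylation.
5. No ring is formed: both benzene rings are bought as olivetol.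

**Assumption:** the target has no stereocentre and no stereogenic double bond, so "single enantiomer" places no demand on the route; olivetol is taken as the commercial starting material.

**Step 1**
Reactants: 1 olivetol (5-pentylbenzene-1,3-diol)
Product: 3 2,4-dihydroxy-6-pentylbenzaldehyde, via aryl iminium salt 2 (not isolated)
Conditions: POCl3 (1.2 equiv), DMF, 0 °C to rt; then H2O, 50 °C
Reagents that add atoms: N,N-dimethylformamide CN(C)C=O; water O
Why: Vilsmeier–Haack formylation attacks the ring carbon ortho to one OH and para to the other (as orcinol gives orcylaldehyde), and hydrolysis of the iminium salt gives the aldehyde; no stereocentre is formed.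

**Step 2**
Reactants: 3 2,4-dihydroxy-6-pentylbenzaldehyde
Product: 4 2-hydroxy-4-methoxy-6-pentylbenzaldehyde
Conditions: MeI (1.1 equiv), K2CO3 (1.1 equiv), acetone, rt
Reagents that add atoms: iodomethane CI
Why: Williamson etherification is selective for the more acidic, unchelated 4-OH because the 2-OH is hydrogen-bonded to the aldehyde.

**Step 3**
Reactants: 4 2-hydroxy-4-methoxy-6-pentylbenzaldehyde
Product: 5 2-hydroxy-4-methoxy-6-pentylbenzoic acid
Conditions: NaClO2, NaH2PO4, 2-methyl-2-butene (excess), t-BuOH/H2O, rt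
Reagents that add atoms: sodium chlorite [Na+].[O-]Cl=O
Why: Pinnick (Lindgren) oxidation takes ArCHO to ArCO2H under buffered mild acid, and the alkene scavenger traps HOCl so the electron-rich phenolic ring is not chlorinated.

**Step 4**
Reactants: 3 2,4-dihydroxy-6-pentylbenzaldehyde
Product: 6 2-hydroxy-4-(methoxymethoxy)-6-pentylbenzaldehyde
Conditions: MOMCl (1.1 equiv), K2CO3, acetone, 0 °C to rt
Reagents that add atoms: chloromethyl methyl ether COCCl
Why: O-alkylation (MOM protection) goes selectively to the free 4-OH for the same chelation reason as in step 2.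

**Step 5**
Reactants: 6 2-hydroxy-4-(methoxymethoxy)-6-pentylbenzaldehyde
Product: 7 2-methoxy-4-(methoxymethoxy)-6-pentylbenzaldehyde
Conditions: MeI (3 equiv), K2CO3, DMF, 40 °C
Reagents that add atoms: iodomethane CI
Why: Williamson etherification under more forcing conditions methylates the remaining chelated 2-OH, while the MOM acetal and the aldehyde are stable to base.

**Step 6**
Reactants: 7 2-methoxy-4-(methoxymethoxy)-6-pentylbenzaldehyde
Product: 8 4-hydroxy-2-methoxy-6-pentylbenzaldehyde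
Conditions: 3 M aq HCl, THF, 50 °C
Reagents that add atoms: none
Why: Acid-catalysed acetal hydrolysis removes the MOM group and leaves the aryl methyl ether and the aldehyde untouched.

**Step 7**
Reactants: 5 2-hydroxy-4-methoxy-6-pentylbenzoic acid; 8 4-hydroxy-2-methoxy-6-pentylbenzaldehyde
Product: 10 4-formyl-3-methoxy-5-pentylphenyl 2-hydroxy-4-methoxy-6-pentylbenzoate, via mixed trifluoroacetic anhydride 9 (not isolated)
Conditions: (CF3CO)2O (3 equiv), toluene, rt, 3 h
Reagents that add atoms: none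
Why: Mixed-anhydride esterification: TFAA activates acid 5, which then acylates the only free phenol of 8, while the chelated, flanked 2-OH of 5 does not compete.

**Step 8**
Reactants: 10 4-formyl-3-methoxy-5-pentylphenyl 2-hydroxy-4-methoxy-6-pentylbenzoate
Product: 11 2'-O-methylperlatolic acid (4-[(2-hydroxy-4-methoxy-6-pentylbenzoyl)oxy]-2-methoxy-6-pentylbenzoic acid)
Conditions: NaClO2, NaH2PO4, 2-methyl-2-butene (large excess), t-BuOH/THF/H2O, 0 °C to rt
Reagents that add atoms: sodium chlorite [Na+].[O-]Cl=O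
Why: Pinnick oxidation is chemoselective for the aldehyde at pH 3–4, where the depside aryl ester is not hydrolysed and scavenged HOCl cannot chlorinate the A-ring.

**Compound list**
1 | olivetol (5-pentylbenzene-1,3-diol) | CCCCCc1cc(O)cc(O)c1 | starting material
2 | [(2,4-dihydroxy-6-pentylphenyl)methylidene]dimethylammonium chloride | CCCCCc1cc(O)cc(O)c1C=[N+](C)C.[Cl-] | intermediate
3 | 2,4-dihydroxy-6-pentylbenzaldehyde | CCCCCc1cc(O)cc(O)c1C=O | intermediate
4 | 2-hydroxy-4-methoxy-6-pentylbenzaldehyde | CCCCCc1cc(OC)cc(O)c1C=O | intermediate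
5 | 2-hydroxy-4-methoxy-6-pentylbenzoic acid | CCCCCc1cc(OC)cc(O)c1C(=O)O | intermediate
6 | 2-hydroxy-4-(methoxymethoxy)-6-pentylbenzaldehyde | CCCCCc1cc(OCOC)cc(O)c1C=O | intermediate
7 | 2-methoxy-4-(methoxymethoxy)-6-pentylbenzaldehyde | CCCCCc1cc(OCOC)cc(OC)c1C=O | intermediate
8 | 4-hydroxy-2-methoxy-6-pentylbenzaldehyde | CCCCCc1cc(O)cc(OC)c1C=O | intermediate
9 | 2-hydroxy-4-methoxy-6-pentylbenzoic trifluoroacetic anhydride | CCCCCc1cc(OC)cc(O)c1C(=O)OC(=O)C(F)(F)F | intermediate
10 | 4-formyl-3-methoxy-5-pentylphenyl 2-hydroxy-4-methoxy-6-pentylbenzoate | CCCCCc1cc(OC)cc(O)c1C(=O)Oc1cc(CCCCC)c(C=O)c(OC)c1 | intermediate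
11 | 2'-O-methylperlatolic acid | CCCCCc1cc(OC)cc(O)c1C(=O)Oc1cc(CCCCC)c(C(=O)O)c(OC)c1 | target

**Total step count:** 8 (convergent).
**Longest linear sequence:** 6 steps (1, 4, 5, 6, 7, 8 from olivetol).

**Steps most likely to fail, with fallbacks**

Step 7 (depside esterification). The free hydroxy acid 5 may self-condense, or the weakly nucleophilic para-formyl phenol 8 may react poorly. The fallback sets out from 4 and comes back at 11. Compound 4 is benzylated (BnBr, K2CO3, DMF) to 2-(benzyloxy)-4-methoxy-6-pentylbenzaldehyde F3. Pinnick oxidation gives 2-(benzyloxy)-4-methoxy-6-pentylbenzoic acid F4. Steglich coupling with 8 (DCC, DMAP, CH2Cl2) gives 4-formyl-3-methoxy-5-pentylphenyl 2-(benzyloxy)-4-methoxy-6-pentylbenzoate F5. A Pinnick oxidation, now on a substrate without a free phenol, gives 4-{[2-(benzyloxy)-4-methoxy-6-pentylbenzoyl]oxy}-2-methoxy-6-pentylbenzoic acid F6. Hydrogenolysis (H2, Pd/C, EtOAc) then gives 11.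

Step 8 (late Pinnick oxidation on the depside). The phenolic A-ring may be chlorinated or the hindered aldehyde may react slowly. The fallback sets out from 7 and comes back at 11, carrying the B-ring carboxyl as a benzyl ester. Compound 7 is oxidised (Pinnick) to 2-methoxy-4-(methoxymethoxy)-6-pentylbenzoic acid F7. Esterification (BnBr, KHCO3, DMF) gives benzyl 2-methoxy-4-(methoxymethoxy)-6-pentylbenzoate F8. Aqueous HCl/THF removes the MOM group to give benzyl 4-hydroxy-2-methoxy-6-pentylbenzoate F9. TFAA/toluene coupling with 5 gives benzyl 4-[(2-hydroxy-4-methoxy-6-pentylbenzoyl)oxy]-2-methoxy-6-pentylbenzoate F10. Hydrogenolysis (H2, Pd/C, EtOAc) gives 11.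

Step 3 (Pinnick oxidation of a chelated, electron-rich phenolic aldehyde). Ring chlorination or slow conversion is possible. The fallback sets out from 4 and comes back at 5. The phenol is capped (Ac2O, pyridine) to give 2-formyl-5-methoxy-3-pentylphenyl acetate F1, which deactivates the ring and breaks the chelate. Oxidation (NaClO2 or KMnO4) gives 2-(acetyloxy)-4-methoxy-6-pentylbenzoic acid F2. Aqueous NaOH followed by acidification removes the acetate and gives 5.

**Further compounds**
F1 | step 3 | 2-formyl-5-methoxy-3-pentylphenyl acetate | CCCCCc1cc(OC)cc(OC(C)=O)c1C=O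
F2 | step 3 | 2-(acetyloxy)-4-methoxy-6-pentylbenzoic acid | CCCCCc1cc(OC)cc(OC(C)=O)c1C(=O)O
F3 | step 7 | 2-(benzyloxy)-4-methoxy-6-pentylbenzaldehyde | CCCCCc1cc(OC)cc(OCc2ccccc2)c1C=O
F4 | step 7 | 2-(benzyloxy)-4-methoxy-6-pentylbenzoic acid | CCCCCc1cc(OC)cc(OCc2ccccc2)c1C(=O)O
F5 | step 7 | 4-formyl-3-methoxy-5-pentylphenyl 2-(benzyloxy)-4-methoxy-6-pentylbenzoate | CCCCCc1cc(OC)cc(OCc2ccccc2)c1C(=O)Oc1cc(CCCCC)c(C=O)c(OC)c1
F6 | step 7 | 4-{[2-(benzyloxy)-4-methoxy-6-pentylbenzoyl]oxy}-2-methoxy-6-pentylbenzoic acid | CCCCCc1cc(OC)cc(OCc2ccccc2)c1C(=O)Oc1cc(CCCCC)c(C(=O)O)c(OC)c1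
F7 | step 8 | 2-methoxy-4-(methoxymethoxy)-6-pentylbenzoic acid | CCCCCc1cc(OCOC)cc(OC)c1C(=O)O
F8 | step 8 | benzyl 2-methoxy-4-(methoxymethoxy)-6-pentylbenzoate | CCCCCc1cc(OCOC)cc(OC)c1C(=O)OCc1ccccc1
F9 | step 8 | benzyl 4-hydroxy-2-methoxy-6-pentylbenzoate | CCCCCc1cc(O)cc(OC)c1C(=O)OCc1ccccc1
F10 | step 8 | benzyl 4-[(2-hydroxy-4-methoxy-6-pentylbenzoyl)oxy]-2-methoxy-6-pentylbenzoate | CCCCCc1cc(OC)cc(O)c1C(=O)Oc1cc(CCCCC)c(C(=O)OCc2ccccc2)c(OC)c1
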